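**Retrosynthetic overview**

1. Isochromene numbering is used: C1(H)=C8a, O2, C3(H)Me, C4H2, C4a=C5(H), C6=O, C7(Me)(O-acyl), C8=O. The last disconnection is the C7–O linoleoyl ester, made from the tertiary alcohol after a triethylsilyl group is removed.
2. The strategy rests on the carbocycle enone C6(=O)–C5=C4a and the pyran enol ether O2–C1=C8a, which meet at C8a. The bicycle is thus the cyclodehydrated Michael adduct of carbon C8a of a C8/C1 keto-aldehyde to a C6–C5≡C4a ynone.
3. Key disconnections: C8a–C4a (carbocycle, closed first) and O2–C1 (pyran, closed second in the same flask), which lead back to one open-chain ynone keto-aldehyde.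
4. The ynone comes from a C6 Weinreb amide and the dianion of (R)-pent-4-yn-2-ol (C6–C5 bond). The acetylide is added while the keto-aldehyde is hidden as its enolate, because a free C8 ketone would not survive it.
5. C7 comes from (R)-lactic acid through its pivalaldehyde acetal (C7–C8 aldol with 3,3-dimethoxypropanal, retention); C3 comes from the pentynol.

Key step: step 9

Remark: ring atoms carry isochromene numbers throughout; 10, 15 and 17 are drawn as keto-aldehydes although they should exist mainly as chelated enols.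

**Route**

Step 1
Reactants: 1 (R)-lactic acid
Product: 2 (2R,5R)-2-tert-butyl-5-methyl-1,3-dioxolan-4-one (cis)
Conditions: t-BuCHO, cat. p-TsOH·H2O, cat. H2SO4, pentane, reflux, azeotropic removal of water; recrystallisation from pentane/Et2O at −78 °C
Reagents that add atoms: pivalaldehyde, CC(C)(C)C=O
Why: Acid-catalysed acetalisation under thermodynamic control (self-regeneration-of-stereocentres template) should give mainly the cis acetal, whose new acetal centre is set by the lactate centre and which is purified by crystallisation.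

Step 2
Reactants: 3 methyl 3,3-dimethoxypropanoate
Product: 4 3,3-dimethoxypropanal
Conditions: i-Bu2AlH (1.05 equiv), CH2Cl2, −78 °C; aq. potassium sodium tartrate; used at once as a solution
Reagents that add atoms: none
Why: Partial reduction of an ester to the aldehyde at −78 °C through the stable aluminium hemiacetal, with immediate use so that the aldehyde does not lose methanol to 3-methoxyacrolein.

Step 3
Reactants: 2 (2R,5R)-2-tert-butyl-5-methyl-1,3-dioxolan-4-one; 4 3,3-dimethoxypropanal
Product: 6 (2R,5S)-2-tert-butyl-5-(1-hydroxy-3,3-dimethoxypropyl)-5-methyl-1,3-dioxolan-4-one (carbinol epimers), via lithium enolate 5 (not isolated)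
Conditions: LiN(i-Pr)2, THF, −78 °C; then 4, −78 °C; AcOH, −78 °C
Reagents that add atoms: none
Why: Aldol addition of the dioxolanone enolate, which is attacked on the face opposite the tert-butyl group, so the new C7–C8 bond replaces the former C–H bond with overall retention; the C8 carbinol forms as a mixture that is removed by oxidation in step 5.

Step 4
Reactants: 6 (2R,5S)-2-tert-butyl-5-(1-hydroxy-3,3-dimethoxypropyl)-5-methyl-1,3-dioxolan-4-one
Product: 7 (2S)-2,3-dihydroxy-N,5,5-trimethoxy-N,2-dimethylpentanamide (C3 epimers)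
Conditions: MeNH(OMe), AlMe3, CH2Cl2, 0 °C to 40 °C; aq. potassium sodium tartrate
Reagents that add atoms: N,O-dimethylhydroxylamine, CNOC
Why: Aluminium-amide aminolysis of a lactone (Weinreb amide formation) at an activated acylal carbonyl, in which the ring oxygen leaves as a hemiacetal that sheds pivalaldehyde on work-up and C7 is not touched.

Step 5
Reactants: 7 (2S)-2,3-dihydroxy-N,5,5-trimethoxy-N,2-dimethylpentanamide
Product: 8 (2S)-2-hydroxy-N,5,5-trimethoxy-N,2-dimethyl-3-oxopentanamide
Conditions: SO3·pyridine, DMSO, i-Pr2NEt, CH2Cl2, 0 °C to rt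
Reagents that add atoms: none
Why: Parikh–Doering oxidation of the secondary alcohol of a secondary/tertiary 1,2-diol, chosen because activated sulfoxide cannot cleave the glycol and the basic medium keeps the free tertiary hydroxyl from closing onto the dimethyl acetal.

Step 6
Reactants: 8 (2S)-2-hydroxy-N,5,5-trimethoxy-N,2-dimethyl-3-oxopentanamide
Product: 9 (2S)-N,5,5-trimethoxy-N,2-dimethyl-3-oxo-2-(triethylsilyloxy)pentanamide
Conditions: Et3SiOTf, 2,6-lutidine, CH2Cl2, −78 °C to −40 °C
Reagents that add atoms: triethylsilyl triflate, CC[Si](CC)(CC)OS(=O)(=O)C(F)(F)F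
Why: Silylation of a tertiary alcohol with a silyl triflate and a hindered pyridine base, which at low temperature should outrun enol silylation of the C8 ketone and activation of the acetal; the ether later blocks 5-endo attack of this oxygen on the ynone and α-ketol shifts.

Step 7
Reactants: 9 (2S)-N,5,5-trimethoxy-N,2-dimethyl-3-oxo-2-(triethylsilyloxy)pentanamide
Product: 10 (2S)-N-methoxy-N,2-dimethyl-3,5-dioxo-2-(triethylsilyloxy)pentanamide
Conditions: 10% aq. oxalic acid on SiO2, CH2Cl2, rt
Reagents that add atoms: water, O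
Why: Mild acid hydrolysis of a dimethyl acetal, eased by the β-keto group, under conditions that a hindered tertiary triethylsilyl ether should survive.

Step 8
Reactants: 10 (2S)-N-methoxy-N,2-dimethyl-3,5-dioxo-2-(triethylsilyloxy)pentanamide; 11 (R)-pent-4-yn-2-ol
Product: 15 (4S,9R)-9-hydroxy-4-methyl-3,5-dioxo-4-(triethylsilyloxy)dec-6-ynal, via lithium enolate 12 (not isolated), via dilithium acetylide alkoxide 13 (not isolated), via trilithium tetrahedral adduct 14 (not isolated)
Conditions: 10, LiN(SiMe3)2 (1.05 equiv), THF, −78 °C; 11, n-BuLi (2 equiv), THF, −78 to 0 °C; combine (3 equiv of 13), −78 to −10 °C; inverse quench into cold 1 M HCl; short SiO2 plug, use at once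
Reagents that add atoms: none
Why: Weinreb ketone synthesis with a lithium acetylide, run with the keto-aldehyde protected in the flask as its non-electrophilic 1,3-dicarbonyl enolate 12 (a known in situ enolate protection) and the C3 hydroxyl as the alkoxide of 13; chelated adduct 14 holds the C6 oxidation level until the cold acidic quench, which also keeps the freed MeNH(OMe) protonated and away from the ynone.

Step 9
Reactants: 15 (4S,9R)-9-hydroxy-4-methyl-3,5-dioxo-4-(triethylsilyloxy)dec-6-ynal
Product: 19 (3R,7R)-3,7-dimethyl-7-(triethylsilyloxy)-3,4-dihydro-6H-isochromene-6,8(7H)-dione, via magnesium enolate 16 (not isolated), via Michael adduct 17 (not isolated), via lactol 18 (not isolated)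
Conditions: MgCl2 (1.1 equiv), Et3N (1.2 equiv), MeCN, 0 °C to rt; then CF3CO2H (2 equiv), rt
Reagents that add atoms: none
Why: Soft enolisation gives magnesium enolate 16, in which the metal bridges the C8 and C1 oxygens and can also bind the C6 carbonyl, so both enolate oxygens are tied up and C8a sits next to the alkyne; C8a then adds to the ynone β-carbon C4a and protonation at C5 gives cyclohexenedione 17 with C4a=C5 in place. This is an intramolecular Michael addition of a 1,3-dicarbonyl carbon to an alkynone, and the carbocycle closes in the 6-endo-dig mode with the enolate double bond inside the new ring. After acidification the C3 hydroxyl attacks the formyl carbon C1 of 17 in a 6-exo-trig hemiacetalisation to lactol 18, which loses water to the enol ether O2–C1=C8a conjugated with C8=O and with the C4a=C5–C6=O enone, as in the pyran closure of azaphilone-type vinylogous esters. No stereocentre is formed (C8a ends sp2), C7 is quaternary and cannot enolise, and C3 is remote from any acidic site, so both keep their configuration. The selectivity needed is carbon over oxygen attack of the ambident enolate (both 6-endo-dig) and Michael addition over base-induced alkyne-to-allene isomerisation; chelation by divalent magnesium, the weak amine base and the absence of a second enolisable carbonyl on the alkyne side are expected to secure it.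

Step 10
Reactants: 19 (3R,7R)-3,7-dimethyl-7-(triethylsilyloxy)-3,4-dihydro-6H-isochromene-6,8(7H)-dione
Product: 20 (3R,7R)-7-hydroxy-3,7-dimethyl-3,4-dihydro-6H-isochromene-6,8(7H)-dione
Conditions: HF·pyridine, pyridine, THF, 0 °C to rt
Reagents that add atoms: none
Why: Fluoride cleavage of a silyl ether under weakly acidic buffered conditions, which avoid the basic media in which the non-enolisable 1,3-dione could open by retro-Claisen attack.

Step 11
Reactants: 20 (3R,7R)-7-hydroxy-3,7-dimethyl-3,4-dihydro-6H-isochromene-6,8(7H)-dione; 21 linoleoyl chloride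
Product: 22 (3R,7R)-3,7-dimethyl-6,8-dioxo-3,4,7,8-tetrahydro-6H-isochromen-7-yl (9Z,12Z)-octadeca-9,12-dienoate (CNP0260084.1)
Conditions: Et3N, DMAP, CH2Cl2, 0 °C to rt, argon, dark
Reagents that add atoms: none
Why: DMAP-catalysed acylation of a tertiary alcohol with an acid chloride (nucleophilic catalysis through the acylpyridinium ion), the usual way to esterify the C7 hydroxyl of azaphilone-type diones; only the O–H bond is broken, so C7 keeps its configuration, and air and light are excluded to protect the skipped Z,Z-diene.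

**Compound list**

1 | (R)-lactic acid | C[C@@H](O)C(=O)O | starting material
2 | (2R,5R)-2-tert-butyl-5-methyl-1,3-dioxolan-4-one | C[C@H]1O[C@@H](C(C)(C)C)OC1=O | intermediate
3 | methyl 3,3-dimethoxypropanoate | COC(OC)CC(=O)OC | starting material
4 | 3,3-dimethoxypropanal | COC(OC)CC=O | intermediate
5 | lithium (2R)-2-tert-butyl-5-methyl-1,3-dioxol-4-olate (enolate of 2) | CC1=C([O-])O[C@H](C(C)(C)C)O1.[Li+] | intermediate (not isolated)
6 | (2R,5S)-2-tert-butyl-5-(1-hydroxy-3,3-dimethoxypropyl)-5-methyl-1,3-dioxolan-4-one (carbinol epimers) | C[C@@]1(C(O)CC(OC)OC)O[C@@H](C(C)(C)C)OC1=O | intermediate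
7 | (2S)-2,3-dihydroxy-N,5,5-trimethoxy-N,2-dimethylpentanamide (C3 epimers) | CON(C)C(=O)[C@@](C)(O)C(O)CC(OC)OC | intermediate
8 | (2S)-2-hydroxy-N,5,5-trimethoxy-N,2-dimethyl-3-oxopentanamide | CON(C)C(=O)[C@@](C)(O)C(=O)CC(OC)OC | intermediate
9 | (2S)-N,5,5-trimethoxy-N,2-dimethyl-3-oxo-2-(triethylsilyloxy)pentanamide | CC[Si](CC)(CC)O[C@](C)(C(=O)N(C)OC)C(=O)CC(OC)OC | intermediate
10 | (2S)-N-methoxy-N,2-dimethyl-3,5-dioxo-2-(triethylsilyloxy)pentanamide | CC[Si](CC)(CC)O[C@](C)(C(=O)N(C)OC)C(=O)CC=O | intermediate
11 | (R)-pent-4-yn-2-ol | C#CC[C@@H](C)O | starting material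
12 | lithium enolate of 10 (C8–O and C1=O cis) | CC[Si](CC)(CC)O[C@](C)(C(=O)N(C)OC)C(/[O-])=C/C=O.[Li+] | intermediate (not isolated)
13 | dilithium (R)-pent-4-yn-2-olate acetylide | [Li+].[Li+].[C-]#CC[C@@H](C)[O-] | intermediate (not isolated)
14 | trilithium tetrahedral adduct at C6 (hemiaminal centre unassigned) | CC[Si](CC)(CC)O[C@@](C)(C(/[O-])=C/C=O)C([O-])(N(C)OC)C#CC[C@@H](C)[O-].[Li+].[Li+].[Li+] | intermediate (not isolated)
15 | (4S,9R)-9-hydroxy-4-methyl-3,5-dioxo-4-(triethylsilyloxy)dec-6-ynal | CC[Si](CC)(CC)O[C@](C(=O)CC=O)(C)C(=O)C#CC[C@@H](C)O | intermediate (key-step precursor)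
16 | chloromagnesium enolate of 15 | CC[Si](CC)(CC)O[C@](C(/[O-])=C/C=O)(C)C(=O)C#CC[C@@H](C)O.[Mg+2].[Cl-] | intermediate (not isolated)
17 | (5R)-2-[(2R)-2-hydroxypropyl]-5-methyl-4,6-dioxo-5-(triethylsilyloxy)cyclohex-2-ene-1-carbaldehyde (C1 unassigned, enolised) | CC[Si](CC)(CC)O[C@]1(C)C(=O)C=C(C[C@@H](C)O)C(C=O)C1=O | intermediate (not isolated)
18 | (3R,7R)-1-hydroxy-1,8a-dihydro lactol of 19 (C1 and C8a unassigned) | CC[Si](CC)(CC)O[C@]1(C)C(=O)C=C2C[C@@H](C)OC(O)C2C1=O | intermediate (not isolated)
19 | (3R,7R)-3,7-dimethyl-7-(triethylsilyloxy)-3,4-dihydro-6H-isochromene-6,8(7H)-dione | CC[Si](CC)(CC)O[C@]1(C)C(=O)C=C2C[C@@H](C)OC=C2C1=O | intermediate (key-step product)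
20 | (3R,7R)-7-hydroxy-3,7-dimethyl-3,4-dihydro-6H-isochromene-6,8(7H)-dione | O[C@]1(C)C(=O)C=C2C[C@@H](C)OC=C2C1=O | intermediate
21 | linoleoyl chloride, (9Z,12Z)-octadeca-9,12-dienoyl chloride | CCCCC/C=C\C/C=C\CCCCCCCC(=O)Cl | starting material
22 | (3R,7R)-3,7-dimethyl-6,8-dioxo-3,4,7,8-tetrahydro-6H-isochromen-7-yl (9Z,12Z)-octadeca-9,12-dienoate | CCCCC/C=C\C/C=C\CCCCCCCC(=O)O[C@]1(C)C(=O)C=C2C[C@@H](C)OC=C2C1=O | target

**Step count**

Total: 11 steps. Longest linear sequence: 10 steps (steps 1 and 3 to 11, from (R)-lactic acid).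

**Steps most likely to fail**

1. Step 9 (key step). The enolate may close through its C8 oxygen (also 6-endo-dig) to a dihydropyranone, or the amine base may isomerise the ynone to an allenone before the C–C bond forms. The fallback uses a Bohlmann–Rahtz-type addition of an enaminone carbon to an ynone and sets out from 10.
 - Condensation of 10 with morpholine (CH2Cl2, MgSO4, rt) gives the morpholine enaminone F1. Its oxygen-centred enolate reactivity is gone, and its C8 carbonyl is a vinylogous amide that a lithium acetylide should spare at −78 °C.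
 - Addition of 13 to the Weinreb amide of F1 as in step 8, with a cold pH 5 buffer quench, gives the enaminone ynone F2.
 - Warming F2 in toluene/AcOH (5:1, 50 °C) lets C8a of the enaminone add to C4a; the C3 hydroxyl then displaces morpholine at C1 by addition–elimination.
 - The route is rejoined at 19.

2. Step 8. Acyl substitution at a hindered amide on a dianionic substrate may be slow; the dilithium reagent may precipitate, the amide may undergo base-induced N–O fragmentation, or the adduct may collapse early and over-add. The fallback keeps C8 as a protected alcohol while the ynone is made and sets out from 7.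
 - Et3SiOTf/2,6-lutidine (−78 to −20 °C) gives the bis(triethylsilyl) ether F3.
 - 11 is converted (NaH, 4-methoxybenzyl chloride) into (R)-4-[(4-methoxybenzyl)oxy]pent-1-yne F4, whose lithium acetylide (n-BuLi, THF, −78 °C) adds to F3 to give the ynone F5.
 - Pyridinium p-toluenesulfonate in MeOH at 0 °C removes the less hindered secondary silyl group and gives the C8 alcohol F6.
 - Dess–Martin periodinane gives the diketone F7.
 - DDQ in wet CH2Cl2 frees the C3 hydroxyl and gives the hydroxy diketone acetal F8.
 - Aqueous oxalic acid on SiO2, as in step 7, unmasks the aldehyde, and the route is rejoined at 15.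

3. Step 4. Attack at a carbonyl next to a quaternary carbon may be slow, and long exposure to the Lewis-acidic aluminium reagent may ionise the dimethyl acetal or cause retro-aldol cleavage. The fallback sets out from 6.
 - LiOH in THF/H2O (0 °C) hydrolyses the acylal ester to the dihydroxy acid F9, with loss of pivalaldehyde.
 - Amide coupling with MeNH(OMe)·HCl, EDC·HCl, HOBt and N-methylmorpholine returns to 7.

**Further compounds**

F1 | step 9 | (2S,4E)-N-methoxy-N,2-dimethyl-5-(morpholin-4-yl)-3-oxo-2-(triethylsilyloxy)pent-4-enamide | CC[Si](CC)(CC)O[C@](C)(C(=O)N(C)OC)C(=O)/C=C/N1CCOCC1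
F2 | step 9 | (1E,4S,9R)-9-hydroxy-4-methyl-1-(morpholin-4-yl)-4-(triethylsilyloxy)dec-1-en-6-yne-3,5-dione | CC[Si](CC)(CC)O[C@](C(=O)/C=C/N1CCOCC1)(C)C(=O)C#CC[C@@H](C)O
F3 | step 8 | (2S)-N,5,5-trimethoxy-N,2-dimethyl-2,3-bis(triethylsilyloxy)pentanamide | CC[Si](CC)(CC)O[C@](C)(C(=O)N(C)OC)C(CC(OC)OC)O[Si](CC)(CC)CC
F4 | step 8 | (R)-4-[(4-methoxybenzyl)oxy]pent-1-yne | C#CC[C@@H](C)OCc1ccc(OC)cc1
F5 | step 8 | (4S,9R)-1,1-dimethoxy-9-[(4-methoxybenzyl)oxy]-4-methyl-3,4-bis(triethylsilyloxy)dec-6-yn-5-one | CC[Si](CC)(CC)O[C@](C)(C(=O)C#CC[C@@H](C)OCc1ccc(OC)cc1)C(CC(OC)OC)O[Si](CC)(CC)CC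
F6 | step 8 | (4S,9R)-3-hydroxy-1,1-dimethoxy-9-[(4-methoxybenzyl)oxy]-4-methyl-4-(triethylsilyloxy)dec-6-yn-5-one | CC[Si](CC)(CC)O[C@](C)(C(=O)C#CC[C@@H](C)OCc1ccc(OC)cc1)C(O)CC(OC)OC
F7 | step 8 | (4S,9R)-1,1-dimethoxy-9-[(4-methoxybenzyl)oxy]-4-methyl-4-(triethylsilyloxy)dec-6-yne-3,5-dione | CC[Si](CC)(CC)O[C@](C)(C(=O)C#CC[C@@H](C)OCc1ccc(OC)cc1)C(=O)CC(OC)OC
F8 | step 8 | (4S,9R)-9-hydroxy-1,1-dimethoxy-4-methyl-4-(triethylsilyloxy)dec-6-yne-3,5-dione | CC[Si](CC)(CC)O[C@](C)(C(=O)C#CC[C@@H](C)O)C(=O)CC(OC)OC
F9 | step 4 | (2S)-2,3-dihydroxy-5,5-dimethoxy-2-methylpentanoic acid | OC(=O)[C@@](C)(O)C(O)CC(OC)OC
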